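The earlier runs and the new flask are simulated from invented constants; the scatter is artificial.

Freeze one number for the south-east flask, which is the flask asked about. This is the frozen loss constant, a pseudo-first-order constant: the natural logarithm of charge over free substrate, divided by time. The reading at 3.00 min puts it at 0.178 /min, and the reading at 1.33 min gives 0.168 /min, so it rises a little across these readings.

in all of them: substrate 0.20 M
- south-east: acid 0.60 mM; the very flask that is asked about, followed so far
- flask: acid 0.600 mM; time 15 min
south-east run (percent of the substrate charged)

| time / min | substrate / % | target / % |
|---|---|---|
| 0.250 | 96.3 | 3.0 |
| 0.333 | 94.4 | 2.5 |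
| 0.500 | 91.9 | 4.0 |
| 0.833 | 87.1 | 7.1 |
| 1.33 | 80.0 | 11.1 |
| 2.00 | 69.9 | 15.7 |
| 3.00 | 58.7 | 22.5 |

(scatter of a reading: 0.3 percentage points)
- part of the substrate that has reacted at 15 min
- pH of the solution at 15 min
- acid is the free proton; pH is minus the decimal logarithm of its molar concentration
- the earlier runs were read with a standard deviation of 0.3 percentage points
- a reading or a percentage of target counts all its forms, free or not
- what has gone from substrate into another species counts as reacted, even if it can come back
- a reading of substrate is of its free form alone

Now turn the question round. For half of the charge to stand free at 15 min, the constant would have to be 0.0462 /min. The reading at 3.00 min stands at 3.85 times that. Whatever has left the free form counts as reacted, so I commit to 93.0% reacted. The readings hold no pH, so I reckon none.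

The forecast, weighing whether “the sink is a reversible complex”, gives 90% and pH 3.25.

The flask gives 88.9% and pH 3.04.

    weak acid ⇌ conjugate base + acid, settled at all times (K = 2.50 × 10⁻⁶ M)
    substrate + acid → weak acid + acid + target (k = 120 /M/min)
    substrate → weak acid + target (k = 0.0140 /min)
    substrate + target ⇌ idle adduct, settled at all times (K = 56.0 /M)

The flask's average constant up to 15 min is 0.147 /min, so my frozen figure stands 4.1 percentage points high. The same flask read at 4.0 min comes to 50.9% by the frozen constant and stands at 51.4%. In this flask, substrate is used through the acid step 5.1 times as fast as by the step without acid just after the start, and 7.8 times as fast at 15 min. At that time the half-life of substrate by the acid step is 6.3 min, shorter than the 50 min by the other step alone.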